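The earlier runs and the new flask were generated by integration with made-up constants, noise included.

In a one-step world the starting material falls with a single time constant, so one number would carry a whole run: the elapsed time divided by ln(charged over left). I call this the mean time constant, the pseudo-first-order view of a curve.

| setting | summer | autumn | spring | flask |
|---|---|---|---|---|
| starting material | 0.064 M | 0.064 M | 0.096 M | 0.064 M |
| solid reagent | 0.048 M | 0.072 M | 0.096 M | 0.0960 M |
| remark | run made earlier | run made earlier | run made earlier |  |
| time |  |  |  | 40 min |

| run | time / min | product / % | starting material / % |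
|---|---|---|---|
| summer | 2.00 | 1.0 | 99.9 |
| summer | 6.00 | 5.1 | 95.5 |
| summer | 12.0 | 14.2 | 85.6 |
| summer | 20.0 | 23.7 | 75.2 |
| summer | 25.0 | 29.0 | 70.4 |
| summer | 30.0 | 33.0 | 66.3 |
| autumn | 2.50 | 1.2 | 98.4 |
| autumn | 4.00 | 2.0 | 97.2 |
| autumn | 8.00 | 8.2 | 92.2 |
| autumn | 12.0 | 14.6 | 86.6 |
| autumn | 20.0 | 25.8 | 73.0 |
| autumn | 30.0 | 40.8 | 59.4 |
| spring | 3.00 | 1.8 | 98.6 |
| spring | 8.00 | 9.5 | 92.2 |
| spring | 15.0 | 21.6 | 78.9 |
| spring | 25.0 | 37.5 | 63.2 |
| spring | 30.0 | 43.6 | 56.3 |

(standard deviation of a reading: 0.5 percentage points)

- given per volume of solution although it is solid: solid reagent
- at the start none of the solid reagent is in solution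

- ochre: doubling the solubility of the solid reagent, all else as stated
- red: doubling the dissolution coefficient of the solid reagent, all else as stated

1. product at 40 min, in percent of the starting material charged
2. the change that raises the amount of product at 40 min, in percent of the starting material charged most ("none" if none brings more than 2 percentage points) (ochre / red / none)
3. amount of product at 40 min, in percent of the starting material charged, after red

You are taking over a flask with [starting material] = 0.064 M and 0.0960 M of solid reagent, none of it dissolved at the start. Don't touch it if it looks dead early on: the autumn run, with the same [starting material], had 2.0% product at 4.00 min.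

That autumn run gives 57.6 min to its last reading, but 63.6 min to 20.0 min, so in that run the mean is shorter at the last reading. The summer run, with less solid, gives a longer one, 73.0 min. Carried to 40 min, my reckoning gives 50.1% product when you come.

The forecast says 59% (54% to 64%), 73% after red, and ochre as the best change, seeing “both steps partly limiting”. My figure lies below its range.

The flask gives 51.7%. Ochre adds 11 percentage points and red adds 5.8 points, which makes 57.5% after red, so the best change is ochre.

    starting material + partner → product, rate k1*[starting material]^1.5*[partner] (k = 0.0340 /M^1.5/s)
    solid reagent ⇌ partner, rate k2*(cs2 - [partner]) while solid is left; crystals form when [partner] > cs2 (solubility = 0.0630 M, k = 0.00180 /s)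

The reckoning with the autumn mean time constant came 1.6 points below this flask. Now read the same flask at 2.5 h: the same 57.6 min gives 92.6% product. That neighbour holds 87.0%, with 13% of the starting material left, a mean time constant of 73.5 min.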